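**Plan**

- Retrosynthesis: add back the C2=C3 double bond (flavanone to pyranone 10); cut C4a–C4, C4–C3 and O1–C2 together (to iodide 5, CO and phenylacetylene); cut C4a–I; cut both C8–prenyl bonds (to 5-methoxyresorcinol).
- Enabling feature (flavanone numbering): in the pyranone ring O1–C2–C3–C4–C4a–C8a, C4 is a ketone between C4a and C3, and O1 is the enol oxygen on C8a next to C4a. C4 can therefore enter as CO between a C4a–I bond and an alkyne; C5 carries OMe, so only the C8a oxygen can close.
- Forward: the carbocycle is made first, by dearomatising gem-diprenylation of the carbon between the two OH groups and iodination of the enol carbon. The pyranone ring is closed second, in a one-pot carbonylative annulation.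
- Stereochemistry: the only stereocentre, (S)-C2, is set last by ligand-controlled CuH 1,4-reduction of C2=C3.

Key step: step 3

Remark: prenyl = 3-methylbut-2-en-1-yl; 4, 5, 8 and 9 are vinylogous acids drawn as one tautomer, and proton shift between the two ring oxygens makes the two ring CH carbons of 4 equivalent.
Remark: L* in step 4 is the DTBM-SEGPHOS antipode that gives (S)-flavanone from 2-phenylchromone in a control run; this sense of induction is assumed to carry over to 10.

**Route**

Step 1
Reactants: 1 5-methoxyresorcinol (5-methoxybenzene-1,3-diol); 2 prenyl bromide (1-bromo-3-methylbut-2-ene, 2.1 equiv)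
Product: 4 5-hydroxy-3-methoxy-6,6-bis(3-methylbut-2-en-1-yl)cyclohexa-2,4-dien-1-one, via 2-prenyl-5-methoxyresorcinol 3 (not isolated)
Conditions: 10 % aq. KOH (3 equiv), slow addition of 2, 0 °C to rt; then dil. HCl; acidic product taken through aq. NaHCO3
Reagents that add atoms: prenyl bromide 2, CC(C)=CCBr
Why: Alkylative dearomatisation by C-alkylation of the resorcinolate: the carbon between the two phenoxide oxygens is ortho to both and is expected to take the first prenyl group (giving 3) and then the second, because gem-dialkylation there leads to a stabilised vinylogous-acid anion as in the gem-diprenylation of hop-acid phloroglucinols, while water as solvent favours C- over O-alkylation.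

Step 2
Reactants: 4 5-hydroxy-3-methoxy-6,6-bis(3-methylbut-2-en-1-yl)cyclohexa-2,4-dien-1-one
Product: 5 5-hydroxy-4-iodo-3-methoxy-6,6-bis(3-methylbut-2-en-1-yl)cyclohexa-2,4-dien-1-one
Conditions: NIS (1.0 equiv), MeCN, 0 °C, dark; used without delay
Reagents that add atoms: N-iodosuccinimide, O=C1CCC(=O)N1I
Why: Electrophilic α-iodination of a cyclic enol (as with dimedone or 4-hydroxycoumarin): the enol carbon between C–OH and C–OMe is far more nucleophilic than the prenyl alkenes, and since tautomerism makes the two ring CH carbons of 4 equivalent, one equivalent of NIS can give only the mono-iodide 5.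

Step 3
Reactants: 5 5-hydroxy-4-iodo-3-methoxy-6,6-bis(3-methylbut-2-en-1-yl)cyclohexa-2,4-dien-1-one; 6 phenylacetylene (1.3 equiv); 7 carbon monoxide
Product: 10 5-methoxy-8,8-bis(3-methylbut-2-en-1-yl)-2-phenyl-4H-chromene-4,7(8H)-dione, via alkynyl ketone 8 (not isolated), via β-diethylaminoenone 9 (not isolated)
Conditions: PdCl2(PPh3)2 (5 mol %), dppp (5 mol %), thiourea (5 mol %), CO (1–3 bar), Et2NH (6 equiv), DMF, 40 °C
Reagents that add atoms: phenylacetylene 6, C#Cc1ccccc1; carbon monoxide 7, [C-]#[O+]
Why: Proposed new method: Pd(0) should insert into the C4a–I bond of 5 (present as its diethylammonium enolate), CO insertion gives an acyl–palladium species, and amine-assisted transfer of the alkynyl group of 6 followed by reductive elimination gives alkynyl ketone 8, which forms C4a–C4 and C4–C3. Diethylamine then adds to the ynone to give aminoenone 9, and the C8a enol oxygen displaces the amine at C2, an addition–elimination that closes the pyranone ring in the 6-endo-dig sense and forms O1–C2. The closest known reaction is the Pd-catalysed carbonylative annulation of 2-iodophenols (or their acetates) with terminal alkynes in diethylamine to flavones; new here is the substrate class, an α-iodo vinylogous acid in place of an iodophenol, for which Sonogashira coupling–cyclisation without CO is the established relative. No stereocentre is created. The step needs carbonylative rather than direct alkynylation, which the CO atmosphere without copper co-catalyst should secure, and 6-endo rather than 5-exo closure, which the secondary-amine relay through 9 secures. The site of ring closure is fixed by the substrate, since C5 is blocked as its methyl ether and the C7 oxygen cannot reach C2.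

Step 4
Reactants: 10 5-methoxy-8,8-bis(3-methylbut-2-en-1-yl)-2-phenyl-4H-chromene-4,7(8H)-dione
Product: 11 griffinone A, (2S)-5-methoxy-8,8-bis(3-methylbut-2-en-1-yl)-2-phenyl-2,3-dihydro-4H-chromene-4,7(8H)-dione
Conditions: Cu(OAc)2 (5 mol %), L* (5.5 mol %), (EtO)2MeSiH (2 equiv), t-BuOH (2 equiv), toluene, 0 °C to rt; pH 7 buffer work-up
Reagents that add atoms: none
Why: CuH-catalysed asymmetric conjugate reduction as established for chromones: the bisphosphine-bound copper hydride adds H to one face of C2, the β-carbon of the C4 enone, which sets (S)-C2 under ligand control, t-BuOH then protonates the copper enolate at C3, and the other enone units (C5=C6, C4a=C8a) carry a donor oxygen on a fully substituted β-carbon and the prenyl alkenes are unactivated, so they should stay untouched.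

**Compound list**

1 | 5-methoxyresorcinol (5-methoxybenzene-1,3-diol) | COc1cc(O)cc(O)c1 | starting material
2 | prenyl bromide (1-bromo-3-methylbut-2-ene) | CC(C)=CCBr | starting material
3 | 2-prenyl-5-methoxyresorcinol, 5-methoxy-2-(3-methylbut-2-en-1-yl)benzene-1,3-diol | COc1cc(O)c(CC=C(C)C)c(O)c1 | intermediate
4 | 5-hydroxy-3-methoxy-6,6-bis(3-methylbut-2-en-1-yl)cyclohexa-2,4-dien-1-one | COC1=CC(=O)C(CC=C(C)C)(CC=C(C)C)C(O)=C1 | intermediate
5 | 5-hydroxy-4-iodo-3-methoxy-6,6-bis(3-methylbut-2-en-1-yl)cyclohexa-2,4-dien-1-one | COC1=CC(=O)C(CC=C(C)C)(CC=C(C)C)C(O)=C1I | intermediate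
6 | phenylacetylene | C#Cc1ccccc1 | starting material
7 | carbon monoxide | [C-]#[O+] | starting material
8 | alkynyl ketone, 5-hydroxy-3-methoxy-6,6-bis(3-methylbut-2-en-1-yl)-4-(3-phenylprop-2-ynoyl)cyclohexa-2,4-dien-1-one | COC1=CC(=O)C(CC=C(C)C)(CC=C(C)C)C(O)=C1C(=O)C#Cc1ccccc1 | intermediate
9 | β-diethylaminoenone, 4-[3-(diethylamino)-3-phenylprop-2-enoyl]-5-hydroxy-3-methoxy-6,6-bis(3-methylbut-2-en-1-yl)cyclohexa-2,4-dien-1-one (enamine geometry not fixed) | COC1=CC(=O)C(CC=C(C)C)(CC=C(C)C)C(O)=C1C(=O)C=C(N(CC)CC)c1ccccc1 | intermediate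
10 | 5-methoxy-8,8-bis(3-methylbut-2-en-1-yl)-2-phenyl-4H-chromene-4,7(8H)-dione | COC1=CC(=O)C(CC=C(C)C)(CC=C(C)C)C2=C1C(=O)C=C(c1ccccc1)O2 | intermediate
11 | griffinone A, (2S)-5-methoxy-8,8-bis(3-methylbut-2-en-1-yl)-2-phenyl-2,3-dihydro-4H-chromene-4,7(8H)-dione | COC1=CC(=O)C(CC=C(C)C)(CC=C(C)C)C2=C1C(=O)C[C@@H](c1ccccc1)O2 | target

Total step count: 4. Longest linear sequence: 4 steps (1 → 4 → 5 → 10 → 11).

**Steps most likely to fail**

Step 3. Several processes can compete with the annulation:
- slow oxidative addition into the C–I bond of the anionic enolate;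
- protodeiodination back to 4;
- capture of the acyl–palladium species by diethylamine to give an amide;
- direct alkynylation followed by 5-endo closure to a furan;
- amine exchange at the C5 methoxy group of the product.

The fallback uses known chemistry, sets out from 4 and returns at 10. Ac2O/Et3N followed by catalytic DMAP (O-acetylation and O→C acyl shift, as for 2-acylcyclohexane-1,3-diones) should give 4-acetyl-5-hydroxy-3-methoxy-6,6-diprenylcyclohexa-2,4-dien-1-one F1. LiHMDS (3.3 equiv) and then benzoyl chloride in THF, −78 °C to rt (Claisen condensation of the polyanion, the one-pot Baker–Venkataraman variant), should give the 1,3-diketone 5-hydroxy-3-methoxy-4-(3-oxo-3-phenylpropanoyl)-6,6-diprenylcyclohexa-2,4-dien-1-one F2. Catalytic p-TsOH in warm toluene should cyclodehydrate F2 through the only free hydroxyl, that on C8a, to give 10.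

Step 1. The first or the second prenyl group may enter at the ring carbon next to OMe, O-alkylation may compete, and the product anion may be alkylated a third time. The fallback sets out from 1 and returns at 3. MOMCl/i-Pr2NEt should give 1-methoxy-3,5-bis(methoxymethoxy)benzene F3. n-BuLi in THF at 0 °C (directed ortho-metalation between the two OMOM groups), then CuI and 2, should give 5-methoxy-1,3-bis(methoxymethoxy)-2-prenylbenzene F4. HCl in MeOH at rt should remove both acetals and give 3 as a single isolated regioisomer. Compound 3 is then taken to 4 with one equivalent of 2 under the conditions of step 1.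

Step 4. Hydride may be delivered to another part of the cross-conjugated system, turnover at the 2-aryl pyranone may be sluggish, facial discrimination may be poor, and ee may erode through retro-oxa-Michael opening at the vinylogous-acid oxygen. The fallback sets out from 5 and returns at 11; it brings in phenyl and the stereocentre together by C–C bond formation.
- The conditions of step 3 with ethynyltrimethylsilane in place of 6 should give the silyl ynone 5-hydroxy-3-methoxy-6,6-diprenyl-4-[3-(trimethylsilyl)prop-2-ynoyl]cyclohexa-2,4-dien-1-one F5.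
- Diethylamine is expected to desilylate F5 to the terminal ynone 5-hydroxy-3-methoxy-4-(prop-2-ynoyl)-6,6-diprenylcyclohexa-2,4-dien-1-one F6.
- Diethylamine should add to F6 to give the aminoenone 4-[(E)-3-(diethylamino)prop-2-enoyl]-5-hydroxy-3-methoxy-6,6-diprenylcyclohexa-2,4-dien-1-one F7.
- F7 should close to the 2-unsubstituted 5-methoxy-8,8-diprenyl-4H-chromene-4,7(8H)-dione F8.
- Asymmetric conjugate arylation of F8 (Pd(OCOCF3)2, t-BuPyOx antipode chosen for 2S, PhB(OH)2, NH4PF6, H2O, ClCH2CH2Cl, 40–60 °C), a reaction known for chromones, should give 11 under near-neutral conditions.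

Further compounds
F1 | step 3 | 4-acetyl-5-hydroxy-3-methoxy-6,6-bis(3-methylbut-2-en-1-yl)cyclohexa-2,4-dien-1-one | COC1=CC(=O)C(CC=C(C)C)(CC=C(C)C)C(O)=C1C(C)=O
F2 | step 3 | 5-hydroxy-3-methoxy-6,6-bis(3-methylbut-2-en-1-yl)-4-(3-oxo-3-phenylpropanoyl)cyclohexa-2,4-dien-1-one | COC1=CC(=O)C(CC=C(C)C)(CC=C(C)C)C(O)=C1C(=O)CC(=O)c1ccccc1
F3 | step 1 | 1-methoxy-3,5-bis(methoxymethoxy)benzene | COCOc1cc(OC)cc(OCOC)c1
F4 | step 1 | 5-methoxy-1,3-bis(methoxymethoxy)-2-(3-methylbut-2-en-1-yl)benzene | COCOc1cc(OC)cc(OCOC)c1CC=C(C)C
F5 | step 4 | 5-hydroxy-3-methoxy-6,6-bis(3-methylbut-2-en-1-yl)-4-[3-(trimethylsilyl)prop-2-ynoyl]cyclohexa-2,4-dien-1-one | COC1=CC(=O)C(CC=C(C)C)(CC=C(C)C)C(O)=C1C(=O)C#C[Si](C)(C)C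
F6 | step 4 | 5-hydroxy-3-methoxy-6,6-bis(3-methylbut-2-en-1-yl)-4-(prop-2-ynoyl)cyclohexa-2,4-dien-1-one | COC1=CC(=O)C(CC=C(C)C)(CC=C(C)C)C(O)=C1C(=O)C#C
F7 | step 4 | 4-[(E)-3-(diethylamino)prop-2-enoyl]-5-hydroxy-3-methoxy-6,6-bis(3-methylbut-2-en-1-yl)cyclohexa-2,4-dien-1-one | COC1=CC(=O)C(CC=C(C)C)(CC=C(C)C)C(O)=C1C(=O)/C=C/N(CC)CC
F8 | step 4 | 5-methoxy-8,8-bis(3-methylbut-2-en-1-yl)-4H-chromene-4,7(8H)-dione | COC1=CC(=O)C(CC=C(C)C)(CC=C(C)C)C2=C1C(=O)C=CO2
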